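**Plan**

- The first retrosynthetic cut is the C4–CH3 bond at the quaternary carbon of the cyclohexadienone ring. C4 carries methyl and prenyl and sits between the enolic C3–OH and C5–OH; without that methyl the ring is an aromatic acylphloroglucinol and the molecule is the achiral methylene-bis(acylphloroglucinol) 11, whose prenyl-bearing ring carbon is a phenolate-type nucleophile with two enantiotopic faces.
- The next cuts are the two aryl–CH2 bonds of the bridge (to monomers 5 and 8, through Mannich base 9), then the aryl–prenyl bond, the aryl O–CH3 bond and the two aryl–acyl bonds, back to phloroglucinol.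
- Forward, no ring is ever closed: both six-membered rings are phloroglucinol rings. The sequence is two acylations, C-prenylation of the butanoyl ring, 4-O-methylation of the hexanoyl ring, Mannich/ortho-quinone-methide union, and a final methyl transfer that dearomatises the prenylated ring.
- The single stereocentre (C4, R) is set in the last step by an engineered SAM-dependent C-methyltransferase, with iodomethane as terminal methyl source.

Key step: step 7

Remark: the β-triketone ring is written in the dienol-one tautomer of the target SMILES, for which C4 is (R) (the other enol tautomers are the same compound), and an (R)-selective methyltransferase variant is assumed to be obtainable by screening and directed evolution.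

**Route**

Step 1
Reactants: 1 phloroglucinol; 2 butanoyl chloride
Product: 3 1-(2,4,6-trihydroxyphenyl)butan-1-one
Conditions: AlCl3 (4 equiv), PhNO2/CH2Cl2, 0 °C to 50 °C; ice/1 M HCl
Reagents that add atoms: none
Why: Friedel–Crafts C-acylation of the very electron-rich triol, which should stop at the mono-ketone because the chelated acyl group deactivates the ring.

Step 2
Reactants: 3 1-(2,4,6-trihydroxyphenyl)butan-1-one; 4 prenyl bromide
Product: 5 1-[2,4,6-trihydroxy-3-(3-methylbut-2-enyl)phenyl]butan-1-one
Conditions: DBU (1.1 equiv), THF, 0 °C to rt, 4 (1.0 equiv) added slowly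
Reagents that add atoms: none
Why: Base-mediated C-alkylation of the acylphloroglucinol anion with an allylic bromide, a standard entry to mono-C-prenyl acylphloroglucinols; the two free ring carbons of 3 are equivalent, and slow addition of one equivalent limits double prenylation.

Step 3
Reactants: 1 phloroglucinol; 6 hexanoyl chloride
Product: 7 1-(2,4,6-trihydroxyphenyl)hexan-1-one
Conditions: AlCl3 (4 equiv), PhNO2/CH2Cl2, 0 °C to 50 °C; ice/1 M HCl
Reagents that add atoms: none
Why: The same Friedel–Crafts mono-acylation as in step 1, with the longer acid chloride.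

Step 4
Reactants: 7 1-(2,4,6-trihydroxyphenyl)hexan-1-one
Product: 8 1-(2,6-dihydroxy-4-methoxyphenyl)hexan-1-one
Conditions: Me2SO4 (1.0 equiv), K2CO3 (1.0 equiv), acetone, rt
Reagents that add atoms: dimethyl sulfate, COS(=O)(=O)OC
Why: Williamson-type phenol O-methylation, selective for the 4-hydroxyl because it is the only one not hydrogen-bonded to the ketone and is the most acidic.

Step 5
Reactants: 5 1-[2,4,6-trihydroxy-3-(3-methylbut-2-enyl)phenyl]butan-1-one
Product: 9 1-[3-[(dimethylamino)methyl]-2,4,6-trihydroxy-5-(3-methylbut-2-enyl)phenyl]butan-1-one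
Conditions: Eschenmoser's salt (1.05 equiv), Et3N (1.1 equiv), CH2Cl2, 0 °C to rt
Reagents that add atoms: N,N-dimethylmethyleneiminium iodide (Eschenmoser's salt), C=[N+](C)C.[I-]
Why: Mannich aminomethylation by the preformed iminium ion at the only unsubstituted ring carbon of 5, so that neither regioisomers nor bis-adducts can form.

Step 6
Reactants: 9 1-[3-[(dimethylamino)methyl]-2,4,6-trihydroxy-5-(3-methylbut-2-enyl)phenyl]butan-1-one; 8 1-(2,6-dihydroxy-4-methoxyphenyl)hexan-1-one
Product: 11 1-[3-[[3-butanoyl-2,4,6-trihydroxy-5-(3-methylbut-2-enyl)phenyl]methyl]-2,6-dihydroxy-4-methoxyphenyl]hexan-1-one, via ortho-quinone methide 10 (not isolated)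
Conditions: 8 (3 equiv), 1,4-dioxane, 100 °C, N2 sweep; excess 8 recovered
Reagents that add atoms: none
Why: Thermal loss of dimethylamine from the phenolic Mannich base gives ortho-quinone methide 10, which is captured in a Friedel–Crafts-type conjugate addition by the ring C–H of 8 between OH and OMe (both such positions are equivalent), and the excess of 8 suppresses a second alkylation of that ring.

Step 7
Reactants: 11 1-[3-[[3-butanoyl-2,4,6-trihydroxy-5-(3-methylbut-2-enyl)phenyl]methyl]-2,6-dihydroxy-4-methoxyphenyl]hexan-1-one; 12 iodomethane
Product: 13 elaphopilosin B, (4R)-2-butanoyl-6-[(3-hexanoyl-2,4-dihydroxy-6-methoxyphenyl)methyl]-3,5-dihydroxy-4-methyl-4-(3-methylbut-2-enyl)cyclohexa-2,5-dien-1-one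
Conditions: evolved (R)-selective SAM-dependent C-methyltransferase, halide methyltransferase, SAH (2 mol %), 12 (1.5 equiv, in portions), potassium phosphate buffer pH 7.5, 10% v/v DMSO, 25 °C, closed vessel; acidify to pH 3, EtOAc
Reagents that add atoms: none
Why: Proposed new method: an active-site base removes the proton of a hydroxyl flanking the prenyl-bearing carbon of the butanoyl ring of 11, and that phenolate carbon, held in line with the S–CH3 bond of SAM, takes the methyl group in an SN2 transfer that forms the C4–CH3 bond, dearomatises the ring and releases 13 as its stabilised β-triketone anion, while the halide methyltransferase remethylates SAH with 12 so that the cofactor turns over. The closest known reaction types are SAM-dependent C-methylations of electron-rich aromatic carbons (dearomatising C3-methylation of indoles, C-methylation of hydroxycoumarins and phloroglucinol-type polyketides, gem-dimethyl formation in polyketide pathways), which are compatible with cofactor recycling from iodomethane. No ring closes in this step. The one new stereocentre (C4, R) has no control element in the achiral substrate and is fixed by the enzyme pose alone: the methyl must reach the Si face of the prenyl-bearing carbon (ranking: C–OH carbon next to the butanoyl-bearing carbon > C–OH carbon next to the bridge-bearing carbon > prenyl CH2). The step needs site selectivity for this carbon over the bridge-bearing carbon, the free C–H of the methoxy ring and the oxygens; the substrate offers only the high electron density of a carbon between two hydroxyls, so the selectivity has to come from a pocket evolved to read the butanoyl and benzyl flanks, with uncatalysed methylation by 12 kept slow by near-neutral water, 25 °C and portionwise dosing.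

**Compound list**

1 | phloroglucinol (benzene-1,3,5-triol) | Oc1cc(O)cc(O)c1 | starting material
2 | butanoyl chloride | CCCC(=O)Cl | starting material
3 | 1-(2,4,6-trihydroxyphenyl)butan-1-one | CCCC(=O)c1c(O)cc(O)cc1O | intermediate
4 | prenyl bromide (1-bromo-3-methylbut-2-ene) | CC(C)=CCBr | starting material
5 | 1-[2,4,6-trihydroxy-3-(3-methylbut-2-enyl)phenyl]butan-1-one | CCCC(=O)c1c(O)cc(O)c(CC=C(C)C)c1O | intermediate
6 | hexanoyl chloride | CCCCCC(=O)Cl | starting material
7 | 1-(2,4,6-trihydroxyphenyl)hexan-1-one | CCCCCC(=O)c1c(O)cc(O)cc1O | intermediate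
8 | 1-(2,6-dihydroxy-4-methoxyphenyl)hexan-1-one | CCCCCC(=O)c1c(O)cc(OC)cc1O | intermediate
9 | 1-[3-[(dimethylamino)methyl]-2,4,6-trihydroxy-5-(3-methylbut-2-enyl)phenyl]butan-1-one | CCCC(=O)c1c(O)c(CN(C)C)c(O)c(CC=C(C)C)c1O | intermediate
10 | 4-butanoyl-3,5-dihydroxy-6-methylidene-2-(3-methylbut-2-enyl)cyclohexa-2,4-dien-1-one (ortho-quinone methide, not isolated) | CCCC(=O)C1=C(O)C(=C)C(=O)C(CC=C(C)C)=C1O | intermediate
11 | 1-[3-[[3-butanoyl-2,4,6-trihydroxy-5-(3-methylbut-2-enyl)phenyl]methyl]-2,6-dihydroxy-4-methoxyphenyl]hexan-1-one | CCCCCC(=O)c1c(O)cc(OC)c(Cc2c(O)c(CC=C(C)C)c(O)c(C(=O)CCC)c2O)c1O | intermediate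
12 | iodomethane | CI | starting material
13 | elaphopilosin B, (4R)-2-butanoyl-6-[(3-hexanoyl-2,4-dihydroxy-6-methoxyphenyl)methyl]-3,5-dihydroxy-4-methyl-4-(3-methylbut-2-enyl)cyclohexa-2,5-dien-1-one | CCCCCC(=O)c1c(O)cc(OC)c(CC2=C(O)[C@@](C)(CC=C(C)C)C(O)=C(C(=O)CCC)C2=O)c1O | target

**Count and risks**

Total steps: 7. Longest linear sequence: 5 (steps 1, 2, 5, 6, 7 from phloroglucinol); the hexanoyl branch (steps 3, 4) joins at step 6.

Steps most likely to fail:

1. Step 7 (proposed new method). No variant may reach useful turnover on so large a substrate, or the methyl may be misdirected to the free C–H of the methoxy ring, to oxygen, to the bridge-bearing carbon or to the wrong face; uncatalysed methylation by iodomethane could also erode the enantiomeric purity. The fallback uses known chemistry, sets out from 5 and returns at 13. Treating 5 with NaOMe and 12 in MeOH at 0 °C to rt (the classical geminal C-alkylation of acylphloroglucinols that leads to acylfilicinic acids) should give racemic 2-butanoyl-3,5-dihydroxy-4-methyl-4-(3-methylbut-2-enyl)cyclohexa-2,5-dien-1-one F1; it is much more acidic than the aromatic C-methyl isomer and can be separated from it by bicarbonate extraction. Preparative chromatography on a chiral stationary phase then gives (4R)-2-butanoyl-3,5-dihydroxy-4-methyl-4-(3-methylbut-2-enyl)cyclohexa-2,5-dien-1-one F2, its configuration to be assigned by chiroptical comparison or crystallography. Eschenmoser's salt with Et3N in CH2Cl2 aminomethylates the only ring C–H of F2 to give (4R)-2-butanoyl-6-[(dimethylamino)methyl]-3,5-dihydroxy-4-methyl-4-(3-methylbut-2-enyl)cyclohexa-2,5-dien-1-one F3. Warming F3 with excess 8 in dioxane releases dimethylamine to the transient (2R)-4-butanoyl-5-hydroxy-2-methyl-6-methylidene-2-(3-methylbut-2-enyl)cyclohex-4-ene-1,3-dione F4, which 8 captures at its ring C–H to give 13; the quaternary centre cannot epimerise on the way.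

2. Step 6. The product keeps one nucleophilic C–H on the methoxy ring and may be alkylated a second time, and the quinone methide 10 may be lost to self-condensation or hetero-Diels–Alder addition to a prenyl olefin. The fallback reverses the roles of the two rings, sets out from 8 and returns at 11. Eschenmoser's salt (1.0 equiv) with Et3N in CH2Cl2 at 0 °C should give 1-[3-[(dimethylamino)methyl]-2,6-dihydroxy-4-methoxyphenyl]hexan-1-one F5. Heating F5 with 5 (1.5 equiv) in dioxane generates 2-hexanoyl-3-hydroxy-5-methoxy-6-methylidenecyclohexa-2,4-dien-1-one F6, and the single free ring carbon of 5 traps it to give 11, so that the nucleophile can react only once.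

3. Step 2. O-prenylation, double prenylation and geminal (dearomatising) prenylation may all compete with mono-C-prenylation. The fallback makes O-alkylation the intended event, sets out from 3 and returns at 5. K2CO3 and 4 in acetone should alkylate the non-chelated, most acidic 4-hydroxyl to give 1-[2,6-dihydroxy-4-(3-methylbut-2-enoxy)phenyl]butan-1-one F7. Montmorillonite K10 in CH2Cl2 at rt then effects the acid-clay [1,3] O-to-C prenyl shift to the ortho carbon (the para position is blocked by the acyl group), which gives 5.

**Further compounds**

F1 | step 7 | racemic 2-butanoyl-3,5-dihydroxy-4-methyl-4-(3-methylbut-2-enyl)cyclohexa-2,5-dien-1-one | CCCC(=O)C1=C(O)C(C)(CC=C(C)C)C(O)=CC1=O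
F2 | step 7 | (4R)-2-butanoyl-3,5-dihydroxy-4-methyl-4-(3-methylbut-2-enyl)cyclohexa-2,5-dien-1-one | CCCC(=O)C1=C(O)[C@](C)(CC=C(C)C)C(O)=CC1=O
F3 | step 7 | (4R)-2-butanoyl-6-[(dimethylamino)methyl]-3,5-dihydroxy-4-methyl-4-(3-methylbut-2-enyl)cyclohexa-2,5-dien-1-one | CCCC(=O)C1=C(O)[C@](C)(CC=C(C)C)C(O)=C(CN(C)C)C1=O
F4 | step 7 | (2R)-4-butanoyl-5-hydroxy-2-methyl-6-methylidene-2-(3-methylbut-2-enyl)cyclohex-4-ene-1,3-dione | CCCC(=O)C1=C(O)C(=C)C(=O)[C@@](C)(CC=C(C)C)C1=O
F5 | step 6 | 1-[3-[(dimethylamino)methyl]-2,6-dihydroxy-4-methoxyphenyl]hexan-1-one | CCCCCC(=O)c1c(O)c(CN(C)C)c(OC)cc1O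
F6 | step 6 | 2-hexanoyl-3-hydroxy-5-methoxy-6-methylidenecyclohexa-2,4-dien-1-one | CCCCCC(=O)C1=C(O)C=C(OC)C(=C)C1=O
F7 | step 2 | 1-[2,6-dihydroxy-4-(3-methylbut-2-enoxy)phenyl]butan-1-one | CCCC(=O)c1c(O)cc(OCC=C(C)C)cc1O
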